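**Strategy.** Ring A of the drimane core carries no functional group on C2 and C3, which lie between C1 (on quaternary C10) and the gem-dimethyl carbon C4. That edge is disconnected as a cis C2=C3 alkene made by ring-closing metathesis, then saturated. The precursor is a monocyclic ring B enone from (R)-carvone, which already holds C5 with the correct configuration, the C8 methyl, C7=C8 and a C9 carbonyl for C11. Its C10 bears methyl and allyl (C1, C2) and its C5 a 2-methyl-4-phenylbut-3-en-2-yl group (C4, C3), trans to each other, so one operation closes ring A and fixes the trans-decalin. Ketone methylenation, hydroboration and a Knoevenagel–Doebner esterification finish the caffeate.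

Key step: step 4

Remark: drimane numbering is used for positions (ring A = C1–C5, C10; ring B = C5–C10; C11 = the CH2O carbon). The target is the caffeate of (−)-drimenol (5S,9S,10S; trans-fused).
Remark: step 2 gives 5 together with its C6 epimer; both give the same enolate 6 in step 3, so the mixture is carried on.

Step 1
Reactants: 1 (R)-(−)-carvone; 2 (E)-β-nitrostyrene
Product: 3 (5R)-2-methyl-5-[(3E)-2-methyl-4-phenylbut-3-en-2-yl]cyclohex-2-en-1-one
Conditions: Fe(acac)3 (30 mol %), PhSiH3, EtOH, 60 °C; 1 in excess (3 equiv) over 2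
Reagents that add atoms: none
Why: Hydrogen atom transfer from an iron hydride to the electron-rich 1,1-disubstituted isopropenyl alkene (the conjugated trisubstituted enone alkene should react far more slowly) gives the tertiary C4 radical, which adds to the β-carbon of 2 and expels NO2 (MHAT-initiated radical alkenylation, reductive alkene–nitroalkene coupling), forming the quaternary C4–C3 bond with (E) geometry and leaving the C5 stereocentre of carvone untouched.

Step 2
Reactants: 3 (5R)-2-methyl-5-[(3E)-2-methyl-4-phenylbut-3-en-2-yl]cyclohex-2-en-1-one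
Product: 5 (5R,6S)-2,6-dimethyl-5-[(3E)-2-methyl-4-phenylbut-3-en-2-yl]cyclohex-2-en-1-one, via lithium enolate 4 (not isolated)
Conditions: LiN(i-Pr)2, THF, −78 °C; then MeI, −78 → 0 °C
Reagents that add atoms: iodomethane, CI
Why: Kinetic deprotonation of the enone at the α′ carbon (C10) and SN2 methylation of enolate 4 (enolate alkylation) should place the methyl mainly trans to the C5 substituent, but this centre is planarised again in step 3, so its configuration does not matter.

Step 3
Reactants: 5 (5R,6S)-2,6-dimethyl-5-[(3E)-2-methyl-4-phenylbut-3-en-2-yl]cyclohex-2-en-1-one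
Product: 7 (5S,6S)-2,6-dimethyl-5-[(3E)-2-methyl-4-phenylbut-3-en-2-yl]-6-(prop-2-en-1-yl)cyclohex-2-en-1-one, via lithium enolate 6 (not isolated)
Conditions: LiN(i-Pr)2, THF/DMPU, −78 °C; then allyl bromide, −78 → 23 °C
Reagents that add atoms: allyl bromide, C=CCBr
Why: In this second α′ enolate alkylation the fully substituted enolate 6 should be attacked by allyl bromide on the face opposite the bulky pseudoaxial C5 substituent, which sets quaternary C10 with allyl trans and methyl cis to the C4 group, the known course of sequential α′-alkylation of carvone and the arrangement needed for a trans ring fusion.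

Step 4
Reactants: 7 (5S,6S)-2,6-dimethyl-5-[(3E)-2-methyl-4-phenylbut-3-en-2-yl]-6-(prop-2-en-1-yl)cyclohex-2-en-1-one
Product: 8 (4aS,8aS)-2,5,5,8a-tetramethyl-4a,5,8,8a-tetrahydronaphthalen-1(4H)-one
Conditions: second-generation Grubbs catalyst RuCl2(H2IMes)(PCy3)(=CHPh) (5 mol %), 1,4-benzoquinone (10 mol %), toluene (5 mM), 80 °C
Reagents that add atoms: none
Why: The ruthenium benzylidene initiates at the unhindered terminal alkene of the C10 allyl group to give a C2 alkylidene, which undergoes intramolecular [2+2] cycloaddition with the styrenyl C3=CHPh alkene and cycloreversion, forming the C2=C3 bond, releasing styrene and regenerating the benzylidene (olefin ring-closing metathesis). The closest known reaction type is the ring-closing metathesis of 1,7-dienes to cyclohexenes next to quaternary carbons, here with a styrenyl terminus as the second partner. Ring A (C1, C2, C3, C4, C5, C10) closes as a six-membered ring by metathesis of the two side-chain alkenes, both reacting carbons ending inside the ring, and the C4 gem-dimethyl group favours the folded conformer (Thorpe–Ingold effect). No stereocentre is created: the trans ring fusion follows from the trans arrangement of the C5 and C10 side chains fixed in step 3, and the ring size enforces the cis geometry of C2=C3. The step needs chemoselectivity between three alkenes, which the substrate secures because the trisubstituted, conjugated C7=C8 alkene is inert to the catalyst, and high dilution keeps intermolecular cross-metathesis of the allyl terminus behind ring closure.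

Step 5
Reactants: 8 (4aS,8aS)-2,5,5,8a-tetramethyl-4a,5,8,8a-tetrahydronaphthalen-1(4H)-one
Product: 9 (4aS,8aS)-2,5,5,8a-tetramethyl-4a,5,6,7,8,8a-hexahydronaphthalen-1(4H)-one
Conditions: H2 (1–4 atm), RhCl(PPh3)3 (5 mol %), benzene, 23 °C
Reagents that add atoms: none
Why: Homogeneous hydrogenation with Wilkinson's catalyst should saturate the cis-disubstituted C2=C3 alkene while the trisubstituted, conjugated C7=C8 alkene and the ketone stay intact, as in the selective reduction of the isopropenyl group of carvone.

Step 6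
Reactants: 9 (4aS,8aS)-2,5,5,8a-tetramethyl-4a,5,6,7,8,8a-hexahydronaphthalen-1(4H)-one
Product: 10 (4aS,8aS)-3,4a,8,8-tetramethyl-4-methylidene-1,4,4a,5,6,7,8,8a-octahydronaphthalene (drima-7,9(11)-diene)
Conditions: Ph3PCH3Br, KOt-Bu, toluene, 90 °C
Reagents that add atoms: methylenetriphenylphosphorane, C=P(c1ccccc1)(c1ccccc1)c1ccccc1, generated from methyltriphenylphosphonium bromide, C[P+](c1ccccc1)(c1ccccc1)c1ccccc1.[Br-]
Why: Wittig methylenation under the salt-free, high-temperature potassium tert-butoxide conditions used for hindered ketones should convert the C9 carbonyl, flanked by quaternary C10 and C8, into the exocyclic C9=C11 alkene.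

Step 7
Reactants: 10 drima-7,9(11)-diene
Product: 12 [(1S,4aS,8aS)-2,5,5,8a-tetramethyl-1,4,4a,5,6,7,8,8a-octahydronaphthalen-1-yl]methanol ((−)-drimenol), via alkylborane 11 (not isolated)
Conditions: 9-BBN, THF, 0 → 60 °C; then NaOH (aq), H2O2, 0 → 23 °C
Reagents that add atoms: 9-borabicyclo[3.3.1]nonane, B1C2CCCC1CCC2 (boron carried in 11 only); hydrogen peroxide, OO
Why: In this hydroboration–oxidation the bulky borane should add boron to the terminal C11 of the 1,1-disubstituted exocyclic alkene (the trisubstituted C7=C8 alkene is much slower) and deliver hydrogen to C9 from the α face opposite the axial C10 methyl, setting 9α-H and 9β-CH2OH, after which alkaline peroxide oxidises C–B to C–O with retention.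

Step 8
Reactants: 12 (−)-drimenol; 13 Meldrum's acid (2,2-dimethyl-1,3-dioxane-4,6-dione)
Product: 14 3-{[(1S,4aS,8aS)-2,5,5,8a-tetramethyl-1,4,4a,5,6,7,8,8a-octahydronaphthalen-1-yl]methoxy}-3-oxopropanoic acid (drimenyl hydrogen malonate)
Conditions: toluene, 100 °C
Reagents that add atoms: none
Why: Thermal acylation of the primary alcohol by Meldrum's acid (ring opening with loss of acetone) should give the malonic half ester without coupling reagents or protecting groups.

Step 9
Reactants: 14 drimenyl hydrogen malonate; 15 3,4-dihydroxybenzaldehyde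
Product: 17 [(1S,4aS,8aS)-2,5,5,8a-tetramethyl-1,4,4a,5,6,7,8,8a-octahydronaphthalen-1-yl]methyl (2E)-3-(3,4-dihydroxyphenyl)prop-2-enoate (CNP0265201.1), via arylidenemalonic half ester 16 (not isolated)
Conditions: pyridine, piperidine (10 mol %), 50 °C
Reagents that add atoms: none
Why: Knoevenagel condensation with Doebner decarboxylation should condense the half ester with the aldehyde and lose CO2 to give the (E)-cinnamate directly, a sequence that tolerates the free catechol.

**Compound list**

1 | (R)-(−)-carvone | CC1=CC[C@@H](C(C)=C)CC1=O | starting material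
2 | (E)-β-nitrostyrene | O=[N+]([O-])/C=C/c1ccccc1 | starting material
3 | (5R)-2-methyl-5-[(3E)-2-methyl-4-phenylbut-3-en-2-yl]cyclohex-2-en-1-one | CC1=CC[C@@H](C(C)(C)/C=C/c2ccccc2)CC1=O | intermediate
4 | lithium (3R)-6-methyl-3-[(3E)-2-methyl-4-phenylbut-3-en-2-yl]cyclohexa-1,5-dien-1-olate | CC1=CC[C@@H](C(C)(C)/C=C/c2ccccc2)C=C1[O-].[Li+] | intermediate
5 | (5R,6S)-2,6-dimethyl-5-[(3E)-2-methyl-4-phenylbut-3-en-2-yl]cyclohex-2-en-1-one (major epimer) | CC1=CC[C@@H](C(C)(C)/C=C/c2ccccc2)[C@H](C)C1=O | intermediate
6 | lithium (3S)-2,6-dimethyl-3-[(3E)-2-methyl-4-phenylbut-3-en-2-yl]cyclohexa-1,5-dien-1-olate | CC1=CC[C@@H](C(C)(C)/C=C/c2ccccc2)C(C)=C1[O-].[Li+] | intermediate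
7 | (5S,6S)-2,6-dimethyl-5-[(3E)-2-methyl-4-phenylbut-3-en-2-yl]-6-(prop-2-en-1-yl)cyclohex-2-en-1-one | CC1=CC[C@@H](C(C)(C)/C=C/c2ccccc2)[C@](C)(CC=C)C1=O | intermediate
8 | (4aS,8aS)-2,5,5,8a-tetramethyl-4a,5,8,8a-tetrahydronaphthalen-1(4H)-one | CC1=CC[C@H]2C(C)(C)C=CC[C@]2(C)C1=O | intermediate
9 | (4aS,8aS)-2,5,5,8a-tetramethyl-4a,5,6,7,8,8a-hexahydronaphthalen-1(4H)-one | CC1=CC[C@H]2C(C)(C)CCC[C@]2(C)C1=O | intermediate
10 | (4aS,8aS)-3,4a,8,8-tetramethyl-4-methylidene-1,4,4a,5,6,7,8,8a-octahydronaphthalene (drima-7,9(11)-diene) | CC1=CC[C@H]2C(C)(C)CCC[C@]2(C)C1=C | intermediate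
11 | 9-{[(1S,4aS,8aR)-2,5,5,8a-tetramethyl-1,4,4a,5,6,7,8,8a-octahydronaphthalen-1-yl]methyl}-9-borabicyclo[3.3.1]nonane | CC1=CC[C@H]2C(C)(C)CCC[C@]2(C)[C@H]1CB1C2CCCC1CCC2 | intermediate
12 | [(1S,4aS,8aS)-2,5,5,8a-tetramethyl-1,4,4a,5,6,7,8,8a-octahydronaphthalen-1-yl]methanol ((−)-drimenol) | CC1=CC[C@H]2C(C)(C)CCC[C@]2(C)[C@H]1CO | intermediate
13 | Meldrum's acid (2,2-dimethyl-1,3-dioxane-4,6-dione) | CC1(C)OC(=O)CC(=O)O1 | starting material
14 | 3-{[(1S,4aS,8aS)-2,5,5,8a-tetramethyl-1,4,4a,5,6,7,8,8a-octahydronaphthalen-1-yl]methoxy}-3-oxopropanoic acid | CC1=CC[C@H]2C(C)(C)CCC[C@]2(C)[C@H]1COC(=O)CC(=O)O | intermediate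
15 | 3,4-dihydroxybenzaldehyde | O=Cc1ccc(O)c(O)c1 | starting material
16 | 3-(3,4-dihydroxyphenyl)-2-({[(1S,4aS,8aS)-2,5,5,8a-tetramethyl-1,4,4a,5,6,7,8,8a-octahydronaphthalen-1-yl]methoxy}carbonyl)prop-2-enoic acid | CC1=CC[C@H]2C(C)(C)CCC[C@]2(C)[C@H]1COC(=O)C(=Cc1ccc(O)c(O)c1)C(=O)O | intermediate
17 | [(1S,4aS,8aS)-2,5,5,8a-tetramethyl-1,4,4a,5,6,7,8,8a-octahydronaphthalen-1-yl]methyl (2E)-3-(3,4-dihydroxyphenyl)prop-2-enoate | CC1=CC[C@H]2C(C)(C)CCC[C@]2(C)[C@H]1COC(=O)/C=C/c1ccc(O)c(O)c1 | target

**Total step count:** 9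
**Longest linear sequence:** 9 steps (from 1 to 17)

**Steps most likely to fail**

Step 4. The ruthenium alkylidene formed at the allyl terminus may fail to engage the internal styrenyl alkene, which sits next to quaternary C4, so that intermolecular cross-metathesis through C2 or isomerisation of the allyl group outruns ring closure. The fallback sets out from 5 and replaces the styrenyl partner by a terminal vinyl group. Lemieux–Johnson cleavage of the styrenyl alkene (OsO4 cat., NaIO4, 2,6-lutidine, dioxane–water; the electron-poor enone alkene should be spared) would give 2-[(1R,2S)-2,4-dimethyl-3-oxocyclohex-4-en-1-yl]-2-methylpropanal F1. Chemoselective Wittig methylenation of the aldehyde (Ph3P=CH2, 1.1 equiv, THF, −78 → 0 °C) would give (5R,6S)-2,6-dimethyl-5-(2-methylbut-3-en-2-yl)cyclohex-2-en-1-one F2. Deprotonation with LiN(i-Pr)2 would give lithium (3S)-2,6-dimethyl-3-(2-methylbut-3-en-2-yl)cyclohexa-1,5-dien-1-olate F3, and allylation as in step 3 would give (5S,6S)-2,6-dimethyl-5-(2-methylbut-3-en-2-yl)-6-(prop-2-en-1-yl)cyclohex-2-en-1-one F4. Ring-closing metathesis of this bis-terminal diene with the second-generation Grubbs catalyst in CH2Cl2 at 40 °C, with loss of ethene, comes back to the route at 8.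

Step 1. The tertiary radical may be intercepted by the enone of a second carvone molecule or reduced to the isopropyl group before it meets 2, and the iron hydride may consume 2 by reduction. The fallback sets out from 1 and generates the same radical by a tin chain instead of hydrogen atom transfer. Markovnikov addition of HBr (33 % in AcOH, 0 °C) to the isopropenyl group would give (5R)-5-(2-bromopropan-2-yl)-2-methylcyclohex-2-en-1-one F5. Radical chain alkenylation with (E)-tributyl(2-phenylethenyl)stannane and AIBN in benzene at 80 °C (bromine abstraction, addition of the tertiary radical to the tin-bearing carbon, β-elimination of the stannyl radical) comes back to the route at 3.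

Step 3. The congested, fully substituted enolate carbon may react at oxygen, react sluggishly, or lose facial selectivity. The fallback sets out from lithium enolate 6 (made from 5 as in step 3) and moves the C–C bond formation to a palladium π-allyl intermediate. O-Acylation with allyl chloroformate (THF/DMPU, −78 °C) would give (3S)-2,6-dimethyl-3-[(3E)-2-methyl-4-phenylbut-3-en-2-yl]cyclohexa-1,5-dien-1-yl prop-2-en-1-yl carbonate F6. Decarboxylative allylation with Pd(PPh3)4 (zerovalent palladium, 5 mol %) in THF at 23 °C (Tsuji allylation: ionisation, loss of CO2, recombination of the π-allylpalladium cation with the enolate at C10 anti to the C5 substituent) comes back to the route at 7.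

**Further compounds**

F1 | step 4 | 2-[(1R,2S)-2,4-dimethyl-3-oxocyclohex-4-en-1-yl]-2-methylpropanal | CC1=CC[C@@H](C(C)(C)C=O)[C@H](C)C1=O
F2 | step 4 | (5R,6S)-2,6-dimethyl-5-(2-methylbut-3-en-2-yl)cyclohex-2-en-1-one | CC1=CC[C@@H](C(C)(C)C=C)[C@H](C)C1=O
F3 | step 4 | lithium (3S)-2,6-dimethyl-3-(2-methylbut-3-en-2-yl)cyclohexa-1,5-dien-1-olate | CC1=CC[C@@H](C(C)(C)C=C)C(C)=C1[O-].[Li+]
F4 | step 4 | (5S,6S)-2,6-dimethyl-5-(2-methylbut-3-en-2-yl)-6-(prop-2-en-1-yl)cyclohex-2-en-1-one | CC1=CC[C@@H](C(C)(C)C=C)[C@](C)(CC=C)C1=O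
F5 | step 1 | (5R)-5-(2-bromopropan-2-yl)-2-methylcyclohex-2-en-1-one | CC1=CC[C@@H](C(C)(C)Br)CC1=O
F6 | step 3 | (3S)-2,6-dimethyl-3-[(3E)-2-methyl-4-phenylbut-3-en-2-yl]cyclohexa-1,5-dien-1-yl prop-2-en-1-yl carbonate | CC1=CC[C@@H](C(C)(C)/C=C/c2ccccc2)C(C)=C1OC(=O)OCC=C
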